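Late in the winter run the product readings lie level within their scatter: 27% at 2.00 h, 26% at 3.00 h, each reading good to 1.5 percentage points. So we ask what the rate did on the way there.

| setting | winter | noon | south-west | north-west | north-east |
|---|---|---|---|---|---|
| starting material | 0.095 M | 0.095 M | 0.095 M | 0.095 M | 0.095 M (fed, over 1.0 h) |
| reagent | 0.095 M | 0.095 M | 0.0950 M (fed, over 1.0 h) | 0.0950 M | 0.0950 M |
| free catalyst | 0.47 mM | 0.23 mM | 0.47 mM | 0.47 mM | 0.47 mM |
| remark | run made earlier | run made earlier | all else is in the flask from the start; the feed brings no volume worth counting | everything together at the start | all else is in the flask from the start; the feed brings no volume worth counting |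
| time |  |  | 5.0 h | 5.0 h | 5.0 h |

winter run (percent of the starting material charged)

| time / h | product / % |
|---|---|
| 0.250 | 7 |
| 0.833 | 20 |
| 1.33 | 23 |
| 2.00 | 27 |
| 3.00 | 26 |

noon run (percent of the starting material charged)

| time / min | product / % |
|---|---|
| 8.00 | 4 |
| 25.0 | 12 |
| 40.0 | 13 |
| 60.0 | 15 |
| 90.0 | 15 |

(readings scatter by 1.5 percentage points)

- a species is counted by the starting material in it: one spent catalyst counts as two
- on the list of suspects stand: starting material + free catalyst -> catalyst intermediate A; catalyst intermediate A -> catalyst intermediate B; reagent + catalyst intermediate B <-> catalyst intermediate C; catalyst intermediate C -> free catalyst + product; 2 catalyst intermediate B -> spent catalyst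

- which flask leads in amount of product, in percent of the starting material charged ("all alike" within 1.5 percentage points) (south-west / north-west / north-east / all alike)
- how much product is there at the end, in percent of the starting material charged: south-west
- how much product is there at the end, in percent of the starting material charged: north-west
- how much product is there at the end, in percent of the starting material charged: north-east

We follow the winter rate, as a fraction of the charge. It opens at 0.280 h⁻¹ and, from 1.33 h to 3.00 h, reads 0.0180 h⁻¹, a loose reading at that size. Around those last two readings 73.5% of the starting material remains, and of the reagent too, since the charges are equal. If the rate goes with each at first power: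

- fall in rate: 15.6
- from starting material: 1.36
- from reagent: 1.36
- remainder, for the working catalyst: 8.42

The remainder is larger than either depletion factor, so the accumulated slowing is mostly catalyst loss. We therefore count the turnover budget, the product made per catalyst charged by the time the readings lie level:

- winter: 53.6
- noon, with half the catalyst: 62.0

North-west repeats the winter recipe, so we expect 26.5%. On the list, a turn takes reagent and a death takes a second catalyst intermediate B. Over its hour a steady feed brings on average 0.5 of the reagent charge, so we give south-west 0.5 of the budget, 13.2%. North-east should exceed the budget, by an amount we cannot reckon.

The forecast puts north-east first: south-west 18% (10% to 25%), north-west 27% (25% to 29%), north-east 34% (27% to 50%). Its south-west stands above ours. Its ground: “Feeding starting material throttles flow into B and keeps reagent high, so B stays low.”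

    starting material + free catalyst → catalyst intermediate A (k = 170 M⁻¹ min⁻¹)
    catalyst intermediate A → catalyst intermediate B (k = 20.0 min⁻¹)
    reagent + catalyst intermediate B ⇌ catalyst intermediate C (K = 6.80 M⁻¹, k = 41.0 M⁻¹ min⁻¹)
    catalyst intermediate C → free catalyst + product (k = 1000 min⁻¹)
    2 catalyst intermediate B → spent catalyst (k = 290 M⁻¹ min⁻¹)

North-east leads with 35.2%, against 31.1% in north-west and 16.8% in south-west, a lead of 4 points over the margin's 1.5 points. With the step from two catalyst intermediate B to spent catalyst struck out, north-east gives 98.4%. In turnovers, south-west paid 34.0, north-west 62.9 and north-east 71.1, against a budget of 53.6. South-west thus drew 0.635 of the budget, against our 0.5.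

The neighbour is south-west with 0.038 M of starting material. The same share of the budget gives 42.1% of that smaller charge, and the flask gives 43.5%.

(The runs are calculated from invented constants, and the scatter is random.)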